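(The numbers of this flask were drawn at random within sensible limits; the run is a simulation.)

If one molecule of target is followed through this flask, the question at each moment is which way it leaves.

starting material 0.020 M; coupling partner 0.0220 M (fed, over 2.5 d); catalyst 20 µM; time 8.0 d

    starting material + coupling partner ⇌ target (K1 = 68.2 L mol⁻¹, k1 = 9.10 L mol⁻¹ h⁻¹)
    starting material + coupling partner ⇌ isomer of the product (K2 = 530 L mol⁻¹, k2 = 0.918 L mol⁻¹ h⁻¹)
    target + catalyst ⇌ isomer of the product + catalyst, rate k3*[catalyst]*[target] forward; the back reaction follows from the equilibrium constant (k3 = 597 L mol⁻¹ h⁻¹)
    coupling partner → decomposed reagent (k4 = 0.0114 h⁻¹)

- the state of affairs at 8.0 d: stopped, and by what, or still going (the coupling partner has run out first / all of the starting material has reacted / forward and back rates have come level / it is still moving)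
- share of the starting material used up at 8.0 d
- target at 8.0 d, in percent of the starting material charged

- the reaction counts as stopped when no species that holds the starting material changes by six tenths of a point or more over the second half of the time
- run time (flask): 8.0 d

A target molecule has two exits: the catalyst turns it into the isomer, or it falls back to starting material and coupling partner.

| Exit of a target molecule | Rate per molecule | Chance |
|---|---|---|
| on to the isomer | 0.0119 h⁻¹ | 8.21 % |
| back to starting material and partner | 0.133 h⁻¹ | 91.8 % |

Down the rate column, falling back is faster than going on. Across the lower row, nearly all departures therefore return to starting material. The half-life of a stay, 5.19 h, is short against 8.0 d, so the target should stand in balance with the free starting material and free partner around it, a pre-equilibrium.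

That gives a rule. The holding number, the equilibrium constant of the coupling step times the partner charge, is 1.50. While that balance lasts, target, as a share of the starting material charged, equals this number times the free share of starting material times the free share of partner, the latter counted against the partner charge.

The reckoning here assumes 0.5 of the starting material free. It lets the whole partner charge decay unbound from mid-feed, down to 15.8 %, and takes 0.5 of that as free; this is a rough guess, not a balance of the partner's forms. The rule then gives 5.92 % target. Conversion stays an assumption here.

The forecast says it is still moving, with conversion 54 % (49 % to 59 %) and target 6 % (4.5 % to 8 %). Its ground: “conversion stalls near half with most product as the isomer”.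

The simulation gives it is still moving, conversion 54.8 % and target 6.16 %, inside both ranges. The flask has not come to rest: target falls from 15.6 % at 4.00 d to 6.16 % at 8.00 d. The holding number, with the free shares 45 % and 8.7 % read at 8.00 d, gives 5.87 %. At 80.0 d, conversion has dropped to 12.2 %: starting material stands at 87.8 %, the isomer at 11.1 %, and partner at 0.811 %. The holding number then gives 1.07 %, and the computed target is 1.10 %.

In the same flask read at 5.0 d, the free shares 43.4 % and 16.9 % give, by the holding number, 11.0 % target. The computed value is 11.5 %.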